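**Strategy.** The lower pyran ring (O1, C2, C3, C4, C4a, C8a) is disconnected at C4–C4a and O1–C2 and is built last, on a pyrogallol ring that already carries the finished upper 4-arylflavan. In one flask an ortho-lithiated lithium phenoxide (carbanion at C4a, oxygen O1, from bromophenol 11) adds to the aldehyde of a cis-epoxy aldehyde holding C2–C4, and the liberated phenol opens the epoxide at C2. The step exploits the adjacent O1/C4a positions of ring A and the para-oxygenated ring B that makes C2 the electrophilic epoxide carbon; addition anti to the epoxide C–O bond and inversion at C2 give the all-cis C2/C3/C4 array.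

Key step: step 10

Remark: the SMILES is read as a (2S)-flavan whose C4 carries, trans to the 2-aryl group, C6 of an all-cis (2R,3R,4R)-flavan-3,4-diol; the upper C4 is S in the free phenol and R in the protected intermediates through the priority rules only, the geometry being the same.

**Step 1**
Reactants: 1 1-(2,3,4-trihydroxyphenyl)ethan-1-one
Product: 2 1-[3,4-bis(benzyloxy)-2-hydroxyphenyl]ethan-1-one
Conditions: BnBr (2.05 equiv), K2CO3 (2.2 equiv), acetone, reflux
Reagents that add atoms: benzyl bromide, BrCc1ccccc1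
Why: Williamson ether synthesis; the 2-hydroxyl is held in a hydrogen bond to the acetyl group and is the least nucleophilic of the three, so alkylation should stop at the 3,4-dibenzyl ether, and no stereocentre is formed.

**Step 2**
Reactants: 2 1-[3,4-bis(benzyloxy)-2-hydroxyphenyl]ethan-1-one
Product: 4 7,8-bis(benzyloxy)-4H-chromen-4-one, via enaminone 3 (not isolated)
Conditions: Me2NCH(OMe)2, toluene, 100 °C; then conc. HCl, CH2Cl2, rt
Reagents that add atoms: N,N-dimethylformamide dimethyl acetal, COC(OC)N(C)C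
Why: Enaminone route to chromones; condensation of the methyl ketone with the amide acetal, then acid-promoted intramolecular conjugate addition of the phenol and loss of dimethylamine, should close the pyranone ring of the upper unit without forming a stereocentre.

**Step 3**
Reactants: 4 7,8-bis(benzyloxy)-4H-chromen-4-one; 5 [4-(benzyloxy)phenyl]boronic acid
Product: 6 (2S)-7,8-bis(benzyloxy)-2-[4-(benzyloxy)phenyl]-2,3-dihydro-4H-chromen-4-one
Conditions: Pd(OCOCF3)2 (5 mol %), (R)-4-tert-butyl-2-(pyridin-2-yl)-4,5-dihydrooxazole (6 mol %), NH4PF6 (30 mol %), H2O (5 equiv), ClCH2CH2Cl, 60 °C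
Reagents that add atoms: none
Why: Palladium-catalysed asymmetric conjugate addition of an arylboronic acid to a chromone; the aryl–palladium species bound to the chiral pyridine-oxazoline ligand adds to one face of C2, and the (R)-ligand is chosen because its sense of induction on cyclic enones corresponds to the 2S flavanone.

**Step 4**
Reactants: 6 (2S)-7,8-bis(benzyloxy)-2-[4-(benzyloxy)phenyl]-2,3-dihydro-4H-chromen-4-one
Product: 7 (2S,4S)-7,8-bis(benzyloxy)-2-[4-(benzyloxy)phenyl]-3,4-dihydro-2H-chromen-4-ol (2,4-cis)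
Conditions: NaBH4, THF/MeOH, 0 °C
Reagents that add atoms: none
Why: Borohydride reduction of a flavanone, which should give mainly the 2,4-cis alcohol (4S) by axial hydride delivery to the conformer with an equatorial 2-aryl group; this centre is made planar again in step 6, so its purity is not critical.

**Step 5**
Reactants: 8 benzene-1,2,3-triol (pyrogallol)
Product: 9 2,2-diphenyl-1,3-benzodioxol-4-ol
Conditions: Ph2CCl2 (1.1 equiv), neat, 170 °C, N2 stream
Reagents that add atoms: dichlorodiphenylmethane, ClC(Cl)(c1ccccc1)c1ccccc1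
Why: Ketal formation by double substitution of the gem-dichloride by two neighbouring phenolic oxygens; only vicinal hydroxyls can form the five-membered ring, so one terminal hydroxyl (the future O1 of the lower unit) stays free and the symmetry of pyrogallol allows a single product.

**Step 6**
Reactants: 7 (2S,4S)-7,8-bis(benzyloxy)-2-[4-(benzyloxy)phenyl]-3,4-dihydro-2H-chromen-4-ol; 9 2,2-diphenyl-1,3-benzodioxol-4-ol (3 equiv)
Product: 10 7-{(2S,4R)-7,8-bis(benzyloxy)-2-[4-(benzyloxy)phenyl]-3,4-dihydro-2H-chromen-4-yl}-2,2-diphenyl-1,3-benzodioxol-4-ol (2,4-trans)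
Conditions: BF3·OEt2 (0.2 equiv), CH2Cl2, −40 → 0 °C
Reagents that add atoms: none
Why: Friedel–Crafts alkylation with loss of water; ionisation of the benzylic 4-hydroxyl gives a cation stabilised by O1 and the 7-benzyloxy group, which phenol 9 should capture with its carbon para to the free hydroxyl, axial attack on the half-chair with an equatorial 2-aryl group setting the 2,4-trans configuration at C4.

**Step 7**
Reactants: 10 7-{(2S,4R)-7,8-bis(benzyloxy)-2-[4-(benzyloxy)phenyl]-3,4-dihydro-2H-chromen-4-yl}-2,2-diphenyl-1,3-benzodioxol-4-ol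
Product: 11 5-bromo-7-{(2S,4R)-7,8-bis(benzyloxy)-2-[4-(benzyloxy)phenyl]-3,4-dihydro-2H-chromen-4-yl}-2,2-diphenyl-1,3-benzodioxol-4-ol
Conditions: NBS (1.0 equiv), i-Pr2NH (0.1 equiv), CH2Cl2, −78 → 0 °C
Reagents that add atoms: N-bromosuccinimide, O=C1CCC(=O)N1Br
Why: Electrophilic aromatic bromination of a phenol, directed by the amine-bound brominating agent to the carbon ortho to the free hydroxyl (the para position is occupied), which is the future C4a; the free phenol should react far faster than the aryl benzyl ethers, and no stereocentre is touched.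

**Step 8**
Reactants: 12 4-(benzyloxy)benzaldehyde; 13 3-chloroprop-1-ene (allyl chloride)
Product: 16 (2S,3R)-2-[4-(benzyloxy)phenyl]-3-ethenyloxirane (cis), via chloroallylborane 14 (not isolated), via chlorohydrin 15 (not isolated)
Conditions: 13, (+)-Ipc2BOMe, LiN(c-C6H11)2, Et2O/THF, −95 °C; BF3·OEt2, then 12, −95 °C; then NaOH, H2O2, 0 °C → rt
Reagents that add atoms: none
Why: γ-Chloroallylboration followed by epoxide closure; lithiated allyl chloride is trapped on boron and rearranges to the (Z)-γ-chloroallylborane 14, which should add to the Re face of aldehyde 12 through a chair six-membered transition state under control of the isopinocampheyl groups to give the syn chlorohydrin 15 (1S,2S), and base then displaces chloride with inversion to give the cis epoxide.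

**Step 9**
Reactants: 16 (2S,3R)-2-[4-(benzyloxy)phenyl]-3-ethenyloxirane
Product: 17 (2S,3S)-3-[4-(benzyloxy)phenyl]oxirane-2-carbaldehyde (cis)
Conditions: O3, CH2Cl2, −78 °C; then PPh3, −78 °C → rt; used crude
Reagents that add atoms: ozone, [O-][O+]=O
Why: Ozonolysis with reductive work-up should cleave the terminal alkene to the aldehyde at −78 °C without touching the two epoxide stereocentres, whose descriptors change to 2S,3S through the priority rules only.

**Step 10**
Reactants: 11 5-bromo-7-{(2S,4R)-7,8-bis(benzyloxy)-2-[4-(benzyloxy)phenyl]-3,4-dihydro-2H-chromen-4-yl}-2,2-diphenyl-1,3-benzodioxol-4-ol; 17 (2S,3S)-3-[4-(benzyloxy)phenyl]oxirane-2-carbaldehyde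
Product: 20 (2R,3R,4R)-6-{(2S,4R)-7,8-bis(benzyloxy)-2-[4-(benzyloxy)phenyl]-3,4-dihydro-2H-chromen-4-yl}-2-[4-(benzyloxy)phenyl]-7,8-(diphenylmethylenedioxy)-3,4-dihydro-2H-chromene-3,4-diol (2,3-cis-3,4-cis), via dilithio species 18 (not isolated), via epoxy alcohol 19 (not isolated)
Conditions: 11, n-BuLi (1.05 equiv), THF, −78 °C; t-BuLi (2.1 equiv), −78 °C; 17 (1.3 equiv), −78 °C; AcOH, −78 → 0 °C; then PPTS (0.1 equiv), CH2Cl2, 0 °C → rt
Reagents that add atoms: none
Why: Bromine–lithium exchange on the lithium phenoxide gives a C4a carbanion that adds to the aldehyde of 17 (organolithium addition to an α,β-epoxy aldehyde), and after protonation the free C8a phenol opens the activated epoxide at C2 under mild acid catalysis (intramolecular phenol opening of an aryl epoxide, the reaction type that closes 2'-hydroxychalcone epoxides to dihydroflavonols). The only ring closed is the lower pyran ring, in a 6-endo-tet mode with respect to the epoxide, O1 attacking C2 anti to the departing epoxide oxygen. C4 is the new stereocentre: the aryllithium should approach the carbonyl anti to the polar epoxide C–O bond and past the small α-hydrogen (non-chelated 1,2-induction, reinforced by the cis-aryl group), giving the 4R erythro epoxy alcohol 19 and hence the 3,4-cis diol. C3 is carried over unchanged from 17, and C2 is inverted from S to R in the SN2-like opening, so the cis-epoxide becomes the 2,3-cis ether. The step needs aldehyde-over-epoxide chemoselectivity (secured at −78 °C by the much higher electrophilicity of the aldehyde), 6-endo over 5-exo regioselectivity (secured by the 4-benzyloxyphenyl group, which stabilises positive charge at C2 but not at C3) and inversion without a free cation (favoured by the weak acid, the low temperature and the intramolecular nucleophile).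

**Step 11**
Reactants: 20 (2R,3R,4R)-6-{(2S,4R)-7,8-bis(benzyloxy)-2-[4-(benzyloxy)phenyl]-3,4-dihydro-2H-chromen-4-yl}-2-[4-(benzyloxy)phenyl]-7,8-(diphenylmethylenedioxy)-3,4-dihydro-2H-chromene-3,4-diol
Product: 21 (2R,3R,4R)-6-[(2S,4S)-7,8-dihydroxy-2-(4-hydroxyphenyl)-3,4-dihydro-2H-chromen-4-yl]-2-(4-hydroxyphenyl)-3,4-dihydro-2H-chromene-3,4,7,8-tetrol
Conditions: H2 (1 atm), Pd(OH)2/C, EtOAc/MeOH, rt
Reagents that add atoms: none
Why: Catalytic hydrogenolysis should remove the four benzyl ethers and the diphenylmethylene ketal as toluene and diphenylmethane under neutral conditions, leaving the five stereocentres and the benzylic C4 hydroxyl untouched.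

**Compound list**

1 | 1-(2,3,4-trihydroxyphenyl)ethan-1-one | CC(=O)c1ccc(O)c(O)c1O | starting material
2 | 1-[3,4-bis(benzyloxy)-2-hydroxyphenyl]ethan-1-one | CC(=O)c1ccc(OCc2ccccc2)c(OCc2ccccc2)c1O | intermediate
3 | (E)-1-[3,4-bis(benzyloxy)-2-hydroxyphenyl]-3-(dimethylamino)prop-2-en-1-one | CN(C)/C=C/C(=O)c1ccc(OCc2ccccc2)c(OCc2ccccc2)c1O | intermediate
4 | 7,8-bis(benzyloxy)-4H-chromen-4-one | O=C1C=COc2c1ccc(OCc1ccccc1)c2OCc1ccccc1 | intermediate
5 | [4-(benzyloxy)phenyl]boronic acid | OB(O)c1ccc(OCc2ccccc2)cc1 | starting material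
6 | (2S)-7,8-bis(benzyloxy)-2-[4-(benzyloxy)phenyl]-2,3-dihydro-4H-chromen-4-one | O=C1C[C@@H](c2ccc(OCc3ccccc3)cc2)Oc2c1ccc(OCc1ccccc1)c2OCc1ccccc1 | intermediate
7 | (2S,4S)-7,8-bis(benzyloxy)-2-[4-(benzyloxy)phenyl]-3,4-dihydro-2H-chromen-4-ol (2,4-cis) | O[C@H]1C[C@@H](c2ccc(OCc3ccccc3)cc2)Oc2c1ccc(OCc1ccccc1)c2OCc1ccccc1 | intermediate
8 | benzene-1,2,3-triol (pyrogallol) | Oc1cccc(O)c1O | starting material
9 | 2,2-diphenyl-1,3-benzodioxol-4-ol | Oc1cccc2OC(c3ccccc3)(c3ccccc3)Oc12 | intermediate
10 | 7-{(2S,4R)-7,8-bis(benzyloxy)-2-[4-(benzyloxy)phenyl]-3,4-dihydro-2H-chromen-4-yl}-2,2-diphenyl-1,3-benzodioxol-4-ol (2,4-trans) | Oc1ccc([C@@H]2C[C@@H](c3ccc(OCc4ccccc4)cc3)Oc3c2ccc(OCc2ccccc2)c3OCc2ccccc2)c2OC(c3ccccc3)(c3ccccc3)Oc12 | intermediate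
11 | 5-bromo-7-{(2S,4R)-7,8-bis(benzyloxy)-2-[4-(benzyloxy)phenyl]-3,4-dihydro-2H-chromen-4-yl}-2,2-diphenyl-1,3-benzodioxol-4-ol | Oc1c(Br)cc([C@@H]2C[C@@H](c3ccc(OCc4ccccc4)cc3)Oc3c2ccc(OCc2ccccc2)c3OCc2ccccc2)c2OC(c3ccccc3)(c3ccccc3)Oc12 | intermediate
12 | 4-(benzyloxy)benzaldehyde | O=Cc1ccc(OCc2ccccc2)cc1 | starting material
13 | 3-chloroprop-1-ene (allyl chloride) | C=CCCl | starting material
14 | (Z)-(3-chloroprop-2-en-1-yl)diisopinocampheylborane, isopinocampheyl groups as in (+)-Ipc2BOMe | Cl/C=C\CB([C@H]1C[C@H]2C[C@@H]([C@@H]1C)C2(C)C)[C@H]1C[C@H]2C[C@@H]([C@@H]1C)C2(C)C | intermediate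
15 | (1S,2S)-1-[4-(benzyloxy)phenyl]-2-chlorobut-3-en-1-ol (syn) | C=C[C@H](Cl)[C@@H](O)c1ccc(OCc2ccccc2)cc1 | intermediate
16 | (2S,3R)-2-[4-(benzyloxy)phenyl]-3-ethenyloxirane (cis) | C=C[C@H]1O[C@H]1c1ccc(OCc2ccccc2)cc1 | intermediate
17 | (2S,3S)-3-[4-(benzyloxy)phenyl]oxirane-2-carbaldehyde (cis) | O=C[C@H]1O[C@H]1c1ccc(OCc2ccccc2)cc1 | intermediate
18 | O,C5-dilithio derivative of 11 (lithium phenoxide with lithium in place of bromine) | [Li]Oc1c([Li])cc([C@@H]2C[C@@H](c3ccc(OCc4ccccc4)cc3)Oc3c2ccc(OCc2ccccc2)c3OCc2ccccc2)c2OC(c3ccccc3)(c3ccccc3)Oc12 | intermediate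
19 | (R)-{7-[(2S,4R)-7,8-bis(benzyloxy)-2-[4-(benzyloxy)phenyl]-3,4-dihydro-2H-chromen-4-yl]-4-hydroxy-2,2-diphenyl-1,3-benzodioxol-5-yl}{(2R,3S)-3-[4-(benzyloxy)phenyl]oxiran-2-yl}methanol | O[C@H](c1cc([C@@H]2C[C@@H](c3ccc(OCc4ccccc4)cc3)Oc3c2ccc(OCc2ccccc2)c3OCc2ccccc2)c2OC(c3ccccc3)(c3ccccc3)Oc2c1O)[C@H]1O[C@H]1c1ccc(OCc2ccccc2)cc1 | intermediate
20 | (2R,3R,4R)-6-{(2S,4R)-7,8-bis(benzyloxy)-2-[4-(benzyloxy)phenyl]-3,4-dihydro-2H-chromen-4-yl}-2-[4-(benzyloxy)phenyl]-7,8-(diphenylmethylenedioxy)-3,4-dihydro-2H-chromene-3,4-diol (2,3-cis-3,4-cis) | C(c1ccccc1)Oc1ccc([C@@H]2C[C@@H](c3cc4c(c5OC(c6ccccc6)(c6ccccc6)Oc35)O[C@H](c3ccc(OCc5ccccc5)cc3)[C@H](O)[C@@H]4O)c3ccc(OCc4ccccc4)c(OCc4ccccc4)c3O2)cc1 | intermediate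
21 | (2R,3R,4R)-6-[(2S,4S)-7,8-dihydroxy-2-(4-hydroxyphenyl)-3,4-dihydro-2H-chromen-4-yl]-2-(4-hydroxyphenyl)-3,4-dihydro-2H-chromene-3,4,7,8-tetrol | Oc1ccc([C@@H]2C[C@@H](c3cc4c(c(O)c3O)O[C@H](c3ccc(O)cc3)[C@H](O)[C@@H]4O)c3ccc(O)c(O)c3O2)cc1 | target

**Step count.** Total: 11 steps. Longest linear sequence: 8 steps (1, 2, 3, 4, 6, 7, 10, 11).

**Steps most likely to fail**

Step 10. The addition to the epoxy aldehyde may show poor facial selectivity, because chelation by the neighbouring lithium phenoxide can compete with the non-chelated pathway. The benzylic epoxide may also ionise in part before ring closure. Either process would erode the 3,4-cis or the 2,3-cis relationship. The fallback sets out from crude epoxy alcohol 19, taken before the acid treatment, and moves C4 to the ketone level. Activated MnO2 in CH2Cl2 should oxidise the ortho-hydroxybenzylic alcohol to the cis-epoxy ketone F1. Sodium acetate in ethanol at room temperature should then let the phenoxide displace the epoxide oxygen at C2 in a non-ionising SN2 closure, as in the cyclisation of 2'-hydroxychalcone epoxides, to give the 2,3-cis-dihydroflavonol F2. Reduction with NaBH4 in THF/MeOH at −20 °C, with hydride entering anti to the axial 3-hydroxyl, should give the 3,4-cis diol, and the route is rejoined at 20.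

Step 6. Alkylation ortho to the free hydroxyl of 9, O-alkylation, formation of the 2,4-cis epimer and self-condensation of the flavanyl cation with ring A of a second molecule of 7 may all compete. The fallback sets out from 9 and blocks the ortho carbon first. Amine-catalysed ortho-bromination (NBS, i-Pr2NH, CH2Cl2, −78 °C) should give 5-bromo-2,2-diphenyl-1,3-benzodioxol-4-ol F3, whose only activated free carbon is para to the hydroxyl. Coupling of F3 (3 equiv) with 7 under the conditions of step 6, again with loss of water from 7, then rejoins the route at 11, and step 7 is no longer needed.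

Step 11. Hydrogenolysis of the doubly activated benzylic C4–O bond, or of the C2–O1 bond, may compete with O-debenzylation. The fallback sets out from 20 and removes the protecting groups while C4 is a carbonyl. MnO2 in CH2Cl2 should oxidise the benzylic 4-hydroxyl selectively to the 2,3-cis-dihydroflavonol F2, the same ketone as in the first fallback. Hydrogenolysis (H2, Pd(OH)2/C, EtOAc/MeOH) should give the free phenolic 2,3-cis-dihydroflavonol F4. Borohydride reduction of this free phenolic dihydroflavonol (NaBH4, EtOH, 0 °C, under argon), a classical reaction of this compound class, should then give the 3,4-cis diol, and the route is rejoined at 21.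

**Further compounds**

F1 | step 10 | {7-[(2S,4R)-7,8-bis(benzyloxy)-2-[4-(benzyloxy)phenyl]-3,4-dihydro-2H-chromen-4-yl]-4-hydroxy-2,2-diphenyl-1,3-benzodioxol-5-yl}{(2S,3S)-3-[4-(benzyloxy)phenyl]oxiran-2-yl}methanone | O=C(c1cc([C@@H]2C[C@@H](c3ccc(OCc4ccccc4)cc3)Oc3c2ccc(OCc2ccccc2)c3OCc2ccccc2)c2OC(c3ccccc3)(c3ccccc3)Oc2c1O)[C@H]1O[C@H]1c1ccc(OCc2ccccc2)cc1
F2 | step 10 | (2R,3S)-6-{(2S,4R)-7,8-bis(benzyloxy)-2-[4-(benzyloxy)phenyl]-3,4-dihydro-2H-chromen-4-yl}-2-[4-(benzyloxy)phenyl]-3-hydroxy-7,8-(diphenylmethylenedioxy)-2,3-dihydro-4H-chromen-4-one (2,3-cis) | C(c1ccccc1)Oc1ccc([C@@H]2C[C@@H](c3cc4c(c5OC(c6ccccc6)(c6ccccc6)Oc35)O[C@H](c3ccc(OCc5ccccc5)cc3)[C@H](O)C4=O)c3ccc(OCc4ccccc4)c(OCc4ccccc4)c3O2)cc1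
F3 | step 6 | 5-bromo-2,2-diphenyl-1,3-benzodioxol-4-ol | Oc1c(Br)ccc2OC(c3ccccc3)(c3ccccc3)Oc12
F4 | step 11 | (2R,3S)-6-[(2S,4S)-7,8-dihydroxy-2-(4-hydroxyphenyl)-3,4-dihydro-2H-chromen-4-yl]-3,7,8-trihydroxy-2-(4-hydroxyphenyl)-2,3-dihydro-4H-chromen-4-one (2,3-cis) | Oc1ccc([C@@H]2C[C@@H](c3cc4c(c(O)c3O)O[C@H](c3ccc(O)cc3)[C@H](O)C4=O)c3ccc(O)c(O)c3O2)cc1
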